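**Retrosynthetic overview**

1. The target is unmasked from a ring A phenol (H at C1, OH at C2) by formylation and oxidation at C1, O-methylation at C2, deallylation and desilylation.
2. The strategy rests on the pattern of ring A: oxygen on C2 and C6 flanking C1, the carbinol chain on C3 beside the C2 oxygen, and hydrogen on C4 and C5. This maps onto a vinylketene (C2, C3, C4, C5) plus an alkynyl ether (C1, C6), so the hindered C6–O–C1′ ether oxygen arrives already bonded to ring B.
3. Key disconnection: photochemical Wolff rearrangement, [2+2] addition, 4π opening and 6π closure between an (S,E)-diazo enone and the ring B aryl ethynyl ether, forming C4–C5, C1–C2, C5–C6 and C2–C3.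
4. The ynol ether comes from 2-methoxy-4-methylphenol and trichloroethene; the diazo enone comes from (S)-benzyl glycidyl ether, which supplies the only stereocentre.
5. Ring order: ring B is bought as an arene; ring A is the only ring formed, in the key step.

Key step: step 15

Assumption: ring A is numbered C1 (CO2H), C2 (OMe), C3 (side chain), C4/C5 (H), C6 (aryloxy); ring B is numbered C1′ (ether O), C2′ (OH), C4′ (CH3), C6′ (CH2OH); CIP analysis of the given SMILES gives (S) at the benzylic carbinol carbon (O > aryl > CH2 > H). In names, ArB = 2-(allyloxy)-6-{[(tert-butyldimethylsilyl)oxy]methyl}-4-methylphenyl, bonded through C1′.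

**Fragment 1: ring B ynol ether**

Step 1
Reactants: 1 2-methoxy-4-methylphenol
Product: 2 2-hydroxy-3-methoxy-5-methylbenzaldehyde
Conditions: hexamethylenetetramine, CF3CO2H, 85 °C; then H2O, 60 °C
Reagents that add atoms: hexamethylenetetramine, C1N2CN3CN1CN(C2)C3; water, O
Why: Duff formylation, in which the iminium ion from protonated hexamethylenetetramine should attack the only free position ortho to the phenol OH (the para position carries the methyl group) and hydride transfer followed by hydrolysis gives the salicylaldehyde.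

Step 2
Reactants: 2 2-hydroxy-3-methoxy-5-methylbenzaldehyde
Product: 3 2,3-dihydroxy-5-methylbenzaldehyde
Conditions: BBr3, CH2Cl2, −78 °C → 20 °C; H2O
Reagents that add atoms: none
Why: Lewis acid cleavage of an aryl methyl ether (bromide attacks the methyl group of the boron-complexed ether), a standard conversion of ortho-vanillins into catechol aldehydes that leaves the formyl group intact.

Step 3
Reactants: 3 2,3-dihydroxy-5-methylbenzaldehyde
Product: 4 3-(allyloxy)-2-hydroxy-5-methylbenzaldehyde
Conditions: NaH (2.2 equiv), DMSO, 20 °C; allyl bromide (1.0 equiv); aq. HCl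
Reagents that add atoms: allyl bromide, C=CCBr
Why: Williamson alkylation of the catecholate dianion, in which the 2-oxide is conjugated with and chelated to the formyl group, so the more basic 3-oxide should be allylated selectively.

Step 4
Reactants: 4 3-(allyloxy)-2-hydroxy-5-methylbenzaldehyde
Product: 5 2-(allyloxy)-6-(hydroxymethyl)-4-methylphenol
Conditions: NaBH4, MeOH, 0 °C
Reagents that add atoms: none
Why: borohydride reduction of an aryl aldehyde, which does not touch the allyl ether.

Step 5
Reactants: 5 2-(allyloxy)-6-(hydroxymethyl)-4-methylphenol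
Product: 6 2-(allyloxy)-6-{[(tert-butyldimethylsilyl)oxy]methyl}-4-methylphenol
Conditions: TBSCl (1.05 equiv), imidazole, CH2Cl2, 0 °C
Reagents that add atoms: tert-butyldimethylsilyl chloride, CC(C)(C)[Si](C)(C)Cl
Why: chemoselective silylation, in which the primary benzylic alcohol should react well ahead of the hydrogen-bonded phenol that carries two ortho substituents.

Step 6
Reactants: 6 2-(allyloxy)-6-{[(tert-butyldimethylsilyl)oxy]methyl}-4-methylphenol; 7 trichloroethene
Product: 9 tert-butyl({3-(allyloxy)-2-[(E)-(1,2-dichlorovinyl)oxy]-5-methylbenzyl}oxy)dimethylsilane, via dichloroacetylene 8 (not isolated)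
Conditions: K2CO3, DMF, 70 °C
Reagents that add atoms: none
Why: addition–elimination of a phenoxide to trichloroethene, in which carbonate dehydrochlorinates 7 to dichloroacetylene (kept in solution, never isolated) and anti addition of phenoxide and a proton gives the (E)-1,2-dichlorovinyl ether.

Step 7
Reactants: 9 tert-butyl({3-(allyloxy)-2-[(E)-(1,2-dichlorovinyl)oxy]-5-methylbenzyl}oxy)dimethylsilane
Product: 12 tert-butyl{[3-(allyloxy)-2-(ethynyloxy)-5-methylbenzyl]oxy}dimethylsilane, via chloroethynyl ether 10 (not isolated), via lithium acetylide 11 (not isolated)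
Conditions: n-BuLi (2.3 equiv), THF, −78 → −40 °C; MeOH, −78 °C
Reagents that add atoms: n-butyllithium, [Li]CCCC (its lithium is held only by intermediate 11)
Why: double elimination of a 1,2-dichlorovinyl ether, in which n-BuLi removes the vinyl proton with loss of chloride to give 10, chlorine–lithium exchange gives 11 and methanol protonates it; allyl alkynyl ethers are made the same way, so the allyl ether should survive at −78 °C, and 12 is used at once.

**Fragment 2: diazo enone**

Step 8
Reactants: 13 (S)-benzyl glycidyl ether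
Product: 14 (S)-1-(benzyloxy)-4-methylpent-4-en-2-ol
Conditions: isopropenylmagnesium bromide, CuI (10 mol %), THF, −40 → −20 °C
Reagents that add atoms: isopropenylmagnesium bromide, CC(=C)[Mg]Br
Why: copper-catalysed Grignard opening of a terminal epoxide at the unsubstituted carbon (SN2), which leaves the C–O bond of the stereocentre untouched, so the (S) configuration of 13 is carried over.

Step 9
Reactants: 14 (S)-1-(benzyloxy)-4-methylpent-4-en-2-ol
Product: 15 (S)-1-(benzyloxy)-4-methylpentane-2,4-diol
Conditions: Co(acac)2 (20 mol %), PhSiH3, O2 (1 atm), THF, 20 °C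
Reagents that add atoms: dioxygen, O=O
Why: Mukaiyama hydration, in which hydrogen-atom transfer from a cobalt hydride to the 1,1-disubstituted alkene gives the tertiary radical that is trapped by O2 and reduced to the tertiary alcohol (Markovnikov), without effect on the stereocentre.

Step 10
Reactants: 15 (S)-1-(benzyloxy)-4-methylpentane-2,4-diol
Product: 16 (S)-1-(benzyloxy)-4-methyl-2,4-bis(triethylsilyloxy)pentane
Conditions: TESOTf (2.5 equiv), 2,6-lutidine, CH2Cl2, −78 → 0 °C
Reagents that add atoms: triethylsilyl trifluoromethanesulfonate, CC[Si](CC)(CC)OS(=O)(=O)C(F)(F)F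
Why: silylation with a silyl triflate, which is reactive enough to cap the tertiary as well as the secondary alcohol.

Step 11
Reactants: 16 (S)-1-(benzyloxy)-4-methyl-2,4-bis(triethylsilyloxy)pentane
Product: 17 (S)-4-methyl-2,4-bis(triethylsilyloxy)pentan-1-ol
Conditions: H2 (1 atm), Pd/C, EtOAc, 20 °C
Reagents that add atoms: none
Why: hydrogenolysis of a benzyl ether, run in ethyl acetate because triethylsilyl ethers are stable there but not in methanol over palladium.

Step 12
Reactants: 17 (S)-4-methyl-2,4-bis(triethylsilyloxy)pentan-1-ol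
Product: 18 (S)-4-methyl-2,4-bis(triethylsilyloxy)pentanal
Conditions: Dess–Martin periodinane, CH2Cl2, 0 → 20 °C
Reagents that add atoms: none
Why: Dess–Martin oxidation under near-neutral conditions, which should not epimerise the α-silyloxy aldehyde; 18 is used without storage.

Step 13
Reactants: 18 (S)-4-methyl-2,4-bis(triethylsilyloxy)pentanal
Product: 19 (S,E)-7-methyl-5,7-bis(triethylsilyloxy)oct-3-en-2-one
Conditions: Ph3P=CHC(O)CH3, CH2Cl2, 20 → 40 °C
Reagents that add atoms: 1-(triphenylphosphoranylidene)propan-2-one, CC(=O)C=P(c1ccccc1)(c1ccccc1)c1ccccc1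
Why: Wittig olefination with a stabilised, non-basic ylide, which should give the (E)-enone and leave the adjacent stereocentre unchanged.

Step 14
Reactants: 19 (S,E)-7-methyl-5,7-bis(triethylsilyloxy)oct-3-en-2-one
Product: 21 (S,E)-1-diazo-7-methyl-5,7-bis(triethylsilyloxy)oct-3-en-2-one, via trifluoroacetyl diketone 20 (not isolated)
Conditions: LiN(SiMe3)2, THF, −78 °C; CF3CO2CH2CF3, −78 °C; then MsN3, Et3N, H2O, MeCN, 20 °C
Reagents that add atoms: methanesulfonyl azide, CS(=O)(=O)N=[N+]=[N-]; 2,2,2-trifluoroethyl trifluoroacetate, O=C(OCC(F)(F)F)C(F)(F)F (its trifluoroacetyl group is held only by intermediate 20)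
Why: detrifluoroacetylative diazo transfer, in which kinetic enolisation at the methyl group and Claisen trifluoroacetylation give 20 and diazo transfer with loss of the trifluoroacetyl group as its sulfonamide gives the diazomethyl enone, avoiding the cycloaddition of diazomethane to enoyl chlorides.

**Key step and endgame**

Step 15
Reactants: 21 (S,E)-1-diazo-7-methyl-5,7-bis(triethylsilyloxy)oct-3-en-2-one; 12 tert-butyl{[3-(allyloxy)-2-(ethynyloxy)-5-methylbenzyl]oxy}dimethylsilane
Product: 26 5-(ArB–O)-2-[(S)-3-methyl-1,3-bis(triethylsilyloxy)butyl]phenol, via vinylketene 22 (not isolated), via vinylcyclobutenone 23 (not isolated), via dienylketene 24 (not isolated), via cyclohexadienone 25 (not isolated)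
Conditions: hν (λ ≥ 300 nm, Pyrex-filtered medium-pressure Hg lamp), degassed ClCH2CH2Cl, 20 °C; then 80 °C in the dark
Reagents that add atoms: none
Why: Light expels N2 from 21 and the alkenyl group shifts from the carbonyl carbon to the carbene carbon (Wolff rearrangement, new C4–C5 bond) to give vinylketene 22, whose ketene C=C adds across the electron-rich alkyne of 12 in a [2+2] cycloaddition (C1–C2 and C5–C6) to give cyclobutenone 23. On warming, 23 opens by reversible 4π electrocyclic cleavage to dienylketene 24, and ring A closes by 6π electrocyclisation between the ketene carbon C2 and the chain-bearing alkene carbon C3 to give dienone 25, which tautomerises to phenol 26. The closest known reaction is the Danheiser benzannulation in its photochemical Wolff variant with alkoxy- and siloxyalkynes, of which an aryl ethynyl ether is a less electron-rich member of the same alkynyl ether class. No stereocentre is created in 26, because the sp3 ring carbons of 23 and 25 are erased on aromatisation and the (S) silyloxy carbon lies outside every reacting π system and is carried through under neutral conditions. The step needs the regiochemistry in which the alkyne CH carbon bonds to the ketene carbonyl carbon, and the polarisation of the ynol ether (nucleophilic terminal carbon, electrophilic ketene carbon) secures it, so that OH ends on C2, H on C1 and OAr on C6. Irradiation above 300 nm, where the diazo enone absorbs and the aryl ethers do not, should keep the allyl aryl ether and the product diaryl ether out of the photochemistry, and the isolated allyl double bond should not compete with the ynol ether for the ketene.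

Step 16
Reactants: 26 5-(ArB–O)-2-[(S)-3-methyl-1,3-bis(triethylsilyloxy)butyl]phenol
Product: 27 6-(ArB–O)-2-hydroxy-3-[(S)-3-methyl-1,3-bis(triethylsilyloxy)butyl]benzaldehyde
Conditions: MgCl2, Et3N, (CH2O)n, THF, 65 °C
Reagents that add atoms: formaldehyde (as paraformaldehyde), C=O
Why: magnesium-mediated ortho-formylation (Casnati–Skattebøl), in which the magnesium phenoxide delivers formaldehyde to C1, the only free ortho carbon, and hydride transfer to a second formaldehyde gives the aldehyde, while the free para carbon C5 is not reached by the chelate.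

Step 17
Reactants: 27 6-(ArB–O)-2-hydroxy-3-[(S)-3-methyl-1,3-bis(triethylsilyloxy)butyl]benzaldehyde
Product: 28 6-(ArB–O)-2-methoxy-3-[(S)-3-methyl-1,3-bis(triethylsilyloxy)butyl]benzaldehyde
Conditions: MeI, K2CO3, DMF, 20 °C
Reagents that add atoms: iodomethane, CI
Why: Williamson methylation of the salicylaldehyde phenoxide, which is the only acidic site in the molecule.

Step 18
Reactants: 28 6-(ArB–O)-2-methoxy-3-[(S)-3-methyl-1,3-bis(triethylsilyloxy)butyl]benzaldehyde
Product: 29 6-(ArB–O)-2-methoxy-3-[(S)-3-methyl-1,3-bis(triethylsilyloxy)butyl]benzoic acid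
Conditions: NaClO2, NaH2PO4, 2-methyl-2-butene, t-BuOH/THF/H2O, 0 → 20 °C
Reagents that add atoms: sodium chlorite, [Na+].[O-]Cl=O
Why: Pinnick oxidation, in which chlorous acid converts the hindered aldehyde into the acid and excess 2-methyl-2-butene removes hypochlorous acid before it can attack the allyl ether or the electron-rich rings.

Step 19
Reactants: 29 6-(ArB–O)-2-methoxy-3-[(S)-3-methyl-1,3-bis(triethylsilyloxy)butyl]benzoic acid
Product: 30 6-(2-hydroxy-6-{[(tert-butyldimethylsilyl)oxy]methyl}-4-methylphenoxy)-2-methoxy-3-[(S)-3-methyl-1,3-bis(triethylsilyloxy)butyl]benzoic acid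
Conditions: Pd(PPh3)4 (5 mol %), morpholine, THF, 20 °C
Reagents that add atoms: none
Why: Tsuji–Trost deallylation, in which zerovalent palladium ionises the allyl aryl ether to a π-allyl complex and the phenoxide, and morpholine takes up the allyl group under neutral conditions.

Step 20
Reactants: 30 6-(2-hydroxy-6-{[(tert-butyldimethylsilyl)oxy]methyl}-4-methylphenoxy)-2-methoxy-3-[(S)-3-methyl-1,3-bis(triethylsilyloxy)butyl]benzoic acid
Product: 31 6-[2-hydroxy-6-(hydroxymethyl)-4-methylphenoxy]-3-[(S)-1,3-dihydroxy-3-methylbutyl]-2-methoxybenzoic acid (CNP0452050.2)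
Conditions: n-Bu4NF, THF, 0 → 20 °C; aq. HCl to pH 4, 0 °C
Reagents that add atoms: none
Why: fluoride-mediated cleavage of all three silyl ethers, chosen because it avoids the acid that could ionise the electron-rich benzylic carbinol, so the (S) centre should be kept; brief acidification to pH 4 frees the carboxylic acid.

**Compound list**

1 | 2-methoxy-4-methylphenol | COc1cc(C)ccc1O | starting material
2 | 2-hydroxy-3-methoxy-5-methylbenzaldehyde | COc1cc(C)cc(C=O)c1O | intermediate
3 | 2,3-dihydroxy-5-methylbenzaldehyde | Oc1cc(C)cc(C=O)c1O | intermediate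
4 | 3-(allyloxy)-2-hydroxy-5-methylbenzaldehyde | C=CCOc1cc(C)cc(C=O)c1O | intermediate
5 | 2-(allyloxy)-6-(hydroxymethyl)-4-methylphenol | C=CCOc1cc(C)cc(CO)c1O | intermediate
6 | 2-(allyloxy)-6-{[(tert-butyldimethylsilyl)oxy]methyl}-4-methylphenol | C=CCOc1cc(C)cc(CO[Si](C)(C)C(C)(C)C)c1O | intermediate
7 | trichloroethene | ClC=C(Cl)Cl | starting material
8 | dichloroacetylene (formed in the flask, step 6) | ClC#CCl | intermediate
9 | tert-butyl({3-(allyloxy)-2-[(E)-(1,2-dichlorovinyl)oxy]-5-methylbenzyl}oxy)dimethylsilane | Cl/C=C(/Cl)Oc1c(OCC=C)cc(C)cc1CO[Si](C)(C)C(C)(C)C | intermediate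
10 | tert-butyl({3-(allyloxy)-2-[(chloroethynyl)oxy]-5-methylbenzyl}oxy)dimethylsilane (formed in the flask, step 7) | ClC#COc1c(OCC=C)cc(C)cc1CO[Si](C)(C)C(C)(C)C | intermediate
11 | lithium acetylide of 12, [(ArB–O)ethynyl]lithium (formed in the flask, step 7) | [Li]C#COc1c(OCC=C)cc(C)cc1CO[Si](C)(C)C(C)(C)C | intermediate
12 | tert-butyl{[3-(allyloxy)-2-(ethynyloxy)-5-methylbenzyl]oxy}dimethylsilane | C#COc1c(OCC=C)cc(C)cc1CO[Si](C)(C)C(C)(C)C | intermediate
13 | (S)-benzyl glycidyl ether | C1O[C@@H]1COCc1ccccc1 | starting material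
14 | (S)-1-(benzyloxy)-4-methylpent-4-en-2-ol | O[C@@H](CC(C)=C)COCc1ccccc1 | intermediate
15 | (S)-1-(benzyloxy)-4-methylpentane-2,4-diol | O[C@@H](CC(C)(C)O)COCc1ccccc1 | intermediate
16 | (S)-1-(benzyloxy)-4-methyl-2,4-bis(triethylsilyloxy)pentane | CC[Si](CC)(CC)O[C@@H](CC(C)(C)O[Si](CC)(CC)CC)COCc1ccccc1 | intermediate
17 | (S)-4-methyl-2,4-bis(triethylsilyloxy)pentan-1-ol | CC[Si](CC)(CC)O[C@@H](CC(C)(C)O[Si](CC)(CC)CC)CO | intermediate
18 | (S)-4-methyl-2,4-bis(triethylsilyloxy)pentanal | CC[Si](CC)(CC)O[C@@H](CC(C)(C)O[Si](CC)(CC)CC)C=O | intermediate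
19 | (S,E)-7-methyl-5,7-bis(triethylsilyloxy)oct-3-en-2-one | CC(=O)/C=C/[C@@H](O[Si](CC)(CC)CC)CC(C)(C)O[Si](CC)(CC)CC | intermediate
20 | (S,E)-1,1,1-trifluoro-9-methyl-7,9-bis(triethylsilyloxy)dec-5-ene-2,4-dione (formed in the flask, step 14) | O=C(CC(=O)/C=C/[C@@H](O[Si](CC)(CC)CC)CC(C)(C)O[Si](CC)(CC)CC)C(F)(F)F | intermediate
21 | (S,E)-1-diazo-7-methyl-5,7-bis(triethylsilyloxy)oct-3-en-2-one | [N-]=[N+]=CC(=O)/C=C/[C@@H](O[Si](CC)(CC)CC)CC(C)(C)O[Si](CC)(CC)CC | intermediate
22 | (S,E)-7-methyl-5,7-bis(triethylsilyloxy)octa-1,3-dien-1-one, the vinylketene (formed in the flask, step 15) | O=C=C/C=C/[C@@H](O[Si](CC)(CC)CC)CC(C)(C)O[Si](CC)(CC)CC | intermediate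
23 | 3-(ArB–O)-4-[(S,E)-5-methyl-3,5-bis(triethylsilyloxy)hex-1-enyl]cyclobut-2-en-1-one, both epimers at C4 (formed in the flask, step 15) | O=C1C=C(Oc2c(OCC=C)cc(C)cc2CO[Si](C)(C)C(C)(C)C)C1/C=C/[C@@H](O[Si](CC)(CC)CC)CC(C)(C)O[Si](CC)(CC)CC | intermediate
24 | (3E,5E,7S)-3-(ArB–O)-9-methyl-7,9-bis(triethylsilyloxy)deca-1,3,5-trien-1-one, ketene carbon and C5 cis across C3=C4 (formed in the flask, step 15) | O=C=C/C(Oc1c(OCC=C)cc(C)cc1CO[Si](C)(C)C(C)(C)C)=C\C=C\[C@@H](O[Si](CC)(CC)CC)CC(C)(C)O[Si](CC)(CC)CC | intermediate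
25 | 3-(ArB–O)-6-[(S)-3-methyl-1,3-bis(triethylsilyloxy)butyl]cyclohexa-2,4-dien-1-one, both epimers at C6 (formed in the flask, step 15) | O=C1C=C(Oc2c(OCC=C)cc(C)cc2CO[Si](C)(C)C(C)(C)C)C=CC1[C@@H](O[Si](CC)(CC)CC)CC(C)(C)O[Si](CC)(CC)CC | intermediate
26 | 5-(ArB–O)-2-[(S)-3-methyl-1,3-bis(triethylsilyloxy)butyl]phenol | Oc1cc(Oc2c(OCC=C)cc(C)cc2CO[Si](C)(C)C(C)(C)C)ccc1[C@@H](O[Si](CC)(CC)CC)CC(C)(C)O[Si](CC)(CC)CC | intermediate
27 | 6-(ArB–O)-2-hydroxy-3-[(S)-3-methyl-1,3-bis(triethylsilyloxy)butyl]benzaldehyde | O=Cc1c(O)c([C@@H](O[Si](CC)(CC)CC)CC(C)(C)O[Si](CC)(CC)CC)ccc1Oc1c(OCC=C)cc(C)cc1CO[Si](C)(C)C(C)(C)C | intermediate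
28 | 6-(ArB–O)-2-methoxy-3-[(S)-3-methyl-1,3-bis(triethylsilyloxy)butyl]benzaldehyde | COc1c([C@@H](O[Si](CC)(CC)CC)CC(C)(C)O[Si](CC)(CC)CC)ccc(Oc2c(OCC=C)cc(C)cc2CO[Si](C)(C)C(C)(C)C)c1C=O | intermediate
29 | 6-(ArB–O)-2-methoxy-3-[(S)-3-methyl-1,3-bis(triethylsilyloxy)butyl]benzoic acid | COc1c([C@@H](O[Si](CC)(CC)CC)CC(C)(C)O[Si](CC)(CC)CC)ccc(Oc2c(OCC=C)cc(C)cc2CO[Si](C)(C)C(C)(C)C)c1C(=O)O | intermediate
30 | 6-(2-hydroxy-6-{[(tert-butyldimethylsilyl)oxy]methyl}-4-methylphenoxy)-2-methoxy-3-[(S)-3-methyl-1,3-bis(triethylsilyloxy)butyl]benzoic acid | COc1c([C@@H](O[Si](CC)(CC)CC)CC(C)(C)O[Si](CC)(CC)CC)ccc(Oc2c(O)cc(C)cc2CO[Si](C)(C)C(C)(C)C)c1C(=O)O | intermediate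
31 | 6-[2-hydroxy-6-(hydroxymethyl)-4-methylphenoxy]-3-[(S)-1,3-dihydroxy-3-methylbutyl]-2-methoxybenzoic acid (CNP0452050.2) | COc1c([C@@H](O)CC(C)(C)O)ccc(Oc2c(O)cc(C)cc2CO)c1C(=O)O | target

**Step count and risks**

Total step count: 20. Longest linear sequence: 13 steps (steps 1–7 or 8–14, then 15–20).

Steps most likely to fail:

1. Step 15 (key benzannulation). The aryl ether chromophores may compete for light and enter photo-Claisen or photo-Fries pathways, or the weakly nucleophilic aryloxyalkyne may capture the vinylketene too slowly, so that ketene dimerisation and alkyne oligomerisation take over. Fallback: the diaryl ether is made by nucleophilic aromatic substitution, setting out from phenol 6 and coming back at aldehyde 28. Commercial 1-(4-fluoro-2-methoxyphenyl)ethan-1-one F1 is converted with LiN(i-Pr)2 and acetone (THF, −78 °C) into the aldol 1-(4-fluoro-2-methoxyphenyl)-3-hydroxy-3-methylbutan-1-one F2. Noyori transfer hydrogenation with RuCl(p-cymene)[(S,S)-TsDPEN] and HCO2H/Et3N should give (S)-1-(4-fluoro-2-methoxyphenyl)-3-methylbutane-1,3-diol F3, with the sense known for acetophenones. TESOTf and 2,6-lutidine give (S)-4-fluoro-2-methoxy-1-[3-methyl-1,3-bis(triethylsilyloxy)butyl]benzene F4. Lithiation between fluorine and methoxy (n-BuLi, THF, −78 °C) and DMF give (S)-6-fluoro-2-methoxy-3-[3-methyl-1,3-bis(triethylsilyloxy)butyl]benzaldehyde F5. The potassium salt of 6 then displaces the fluoride ortho to the formyl group (K2CO3, DMF, 90 °C) to give 28, and steps 18–20 follow unchanged.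

2. Step 16 (formylation at C1). Carbon–carbon bond formation at the carbon flanked by the magnesium phenoxide and the bulky aryloxy group may be slow. Prolonged heating could then allow loss of the benzylic silyloxy group through an ortho-quinone methide, cleavage of triethylsilyl ethers by the magnesium salt, or methoxymethyl ether formation. Fallback: halogenation and carboxylation, setting out from phenol 26 and coming back at acid 29. Amine-directed ortho-bromination (NBS, catalytic i-Pr2NH, CH2Cl2, 0 °C) gives 2-bromo-3-(ArB–O)-6-[(S)-3-methyl-1,3-bis(triethylsilyloxy)butyl]phenol F6. MeI and K2CO3 give 2-bromo-1-(ArB–O)-3-methoxy-4-[(S)-3-methyl-1,3-bis(triethylsilyloxy)butyl]benzene F7. Bromine–lithium exchange (n-BuLi, THF, −78 °C) followed by CO2 and acidification to pH 4 gives 29, and steps 19–20 follow unchanged.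

3. Step 6 (dichlorovinyl ether). The hindered, di-ortho-substituted phenoxide may add too slowly to short-lived dichloroacetylene, and hot carbonate may cause migration or loss of the benzylic silyl group. Fallback: the order of operations is changed, setting out from aldehyde 4 and coming back at 9. The chelated phenoxide of 4, which carries no silyl group, is treated with trichloroethene 7 (K2CO3, DMF, 70 °C) to give 3-(allyloxy)-2-{[(E)-1,2-dichlorovinyl]oxy}-5-methylbenzaldehyde F8. NaBH4 in MeOH gives {3-(allyloxy)-2-{[(E)-1,2-dichlorovinyl]oxy}-5-methylphenyl}methanol F9, and TBSCl with imidazole gives 9.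

Further compounds
F1 | step 15 | 1-(4-fluoro-2-methoxyphenyl)ethan-1-one (bought) | CC(=O)c1ccc(F)cc1OC
F2 | step 15 | 1-(4-fluoro-2-methoxyphenyl)-3-hydroxy-3-methylbutan-1-one | CC(C)(O)CC(=O)c1ccc(F)cc1OC
F3 | step 15 | (S)-1-(4-fluoro-2-methoxyphenyl)-3-methylbutane-1,3-diol | COc1cc(F)ccc1[C@@H](O)CC(C)(C)O
F4 | step 15 | (S)-4-fluoro-2-methoxy-1-[3-methyl-1,3-bis(triethylsilyloxy)butyl]benzene | COc1cc(F)ccc1[C@@H](O[Si](CC)(CC)CC)CC(C)(C)O[Si](CC)(CC)CC
F5 | step 15 | (S)-6-fluoro-2-methoxy-3-[3-methyl-1,3-bis(triethylsilyloxy)butyl]benzaldehyde | COc1c([C@@H](O[Si](CC)(CC)CC)CC(C)(C)O[Si](CC)(CC)CC)ccc(F)c1C=O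
F6 | step 16 | 2-bromo-3-(ArB–O)-6-[(S)-3-methyl-1,3-bis(triethylsilyloxy)butyl]phenol | Oc1c(Br)c(Oc2c(OCC=C)cc(C)cc2CO[Si](C)(C)C(C)(C)C)ccc1[C@@H](O[Si](CC)(CC)CC)CC(C)(C)O[Si](CC)(CC)CC
F7 | step 16 | 2-bromo-1-(ArB–O)-3-methoxy-4-[(S)-3-methyl-1,3-bis(triethylsilyloxy)butyl]benzene | COc1c(Br)c(Oc2c(OCC=C)cc(C)cc2CO[Si](C)(C)C(C)(C)C)ccc1[C@@H](O[Si](CC)(CC)CC)CC(C)(C)O[Si](CC)(CC)CC
F8 | step 6 | 3-(allyloxy)-2-{[(E)-1,2-dichlorovinyl]oxy}-5-methylbenzaldehyde | Cl/C=C(/Cl)Oc1c(OCC=C)cc(C)cc1C=O
F9 | step 6 | {3-(allyloxy)-2-{[(E)-1,2-dichlorovinyl]oxy}-5-methylphenyl}methanol | Cl/C=C(/Cl)Oc1c(OCC=C)cc(C)cc1CO
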